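**Plan**

- Retrosynthesis: the ring B quinone is traced back to a para-methoxyphenol held as its benzyl ether, C2 of the pyran ring is raised to the lactol level, and the pyran ring is then cut at C3–C4 and O1–C2.
- Enabling feature: O1 and C4 sit on the adjacent carbons C8a and C4a of ring A, so ring A can act as an ortho-quinone methide (C4 its exocyclic CH2, O1 its carbonyl oxygen), while C2, C3 and ring B arrive together as an arylacetaldehyde.
- Forward: sulfone 7 (ring A, latent quinone methide) comes in four steps from 2,3,4-trimethoxybenzaldehyde and aldehyde 18 (ring B with C2 and C3) in five steps from 1,2,3,4-tetramethoxybenzene. Their amine-catalysed annulation closes the pyran ring, the only ring made in the route.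
- End game: lactol deoxygenation, debenzylation, oxidation of ring B to the quinone.
- Stereochemistry: the single stereocentre, C3 (S), is set in the annulation by the enamine of (S)-α,α-diphenylprolinol trimethylsilyl ether and is secured by prompt removal of the lactol.

Key step: step 10

Remark on the chemistry: the sense of induction is assigned from the usual shielding model for enamines of (S)-diarylprolinol silyl ethers. It corresponds to (S) at C3 in 20–23 (CIP order C2 > ring B carbon > C4 > H throughout). The (R)-catalyst is the remedy should the opposite sense be found.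

**Route**

Step 1
Reactants: 1 2,3,4-trimethoxybenzaldehyde
Product: 3 2,3,4-trimethoxyphenol, via aryl formate 2 (not isolated)
Conditions: 30% H2O2, H2SO4 (cat.), MeOH, rt
Reagents that add atoms: hydrogen peroxide, OO
Why: In this acid-catalysed Dakin oxidation the ortho/para-methoxylated aryl group migrates in preference to hydride in the peroxide adduct, and formate 2 is methanolysed in the same pot.

Step 2
Reactants: 3 2,3,4-trimethoxyphenol
Product: 4 2-hydroxy-3,4,5-trimethoxybenzaldehyde
Conditions: MgCl2, Et3N, (CH2O)n, MeCN, reflux; aq HCl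
Reagents that add atoms: formaldehyde (as paraformaldehyde), C=O
Why: In this magnesium-mediated ortho-formylation (Casnati–Skattebøl) the magnesium phenoxide delivers formaldehyde to the only free ortho carbon, and the hydroxymethyl stage is oxidised by hydride transfer to a second formaldehyde.

Step 3
Reactants: 4 2-hydroxy-3,4,5-trimethoxybenzaldehyde
Product: 5 6-(hydroxymethyl)-2,3,4-trimethoxyphenol
Conditions: NaBH4, MeOH, 0 °C
Reagents that add atoms: none
Why: Borohydride reduction of the aryl aldehyde to the benzylic alcohol should be clean because nothing else in 4 is reducible.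

Step 4
Reactants: 5 6-(hydroxymethyl)-2,3,4-trimethoxyphenol; 6 sodium p-toluenesulfinate
Product: 7 2,3,4-trimethoxy-6-(tosylmethyl)phenol
Conditions: HCO2H/H2O, rt
Reagents that add atoms: none
Why: In this acid-promoted SN1-type substitution the ortho-hydroxybenzyl alcohol ionises to a benzylic cation (protonated quinone methide) that the sulfinate traps at sulfur, the standard access to 2-(sulfonylmethyl)phenols.

Step 5
Reactants: 8 1,2,3,4-tetramethoxybenzene
Product: 11 2,3,4,5-tetramethoxyphenol, via aryllithium 9 (not isolated), via arylboronate 10 (not isolated)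
Conditions: n-BuLi, TMEDA, THF, 0 °C; B(OMe)3, −78 °C to rt; H2O2, AcOH, 0 °C to rt
Reagents that add atoms: hydrogen peroxide, OO
Why: Directed ortho-metalation next to a methoxy group (the two free positions are equivalent), borylation and oxidative C–B cleavage should give the phenol in one pot.

Step 6
Reactants: 11 2,3,4,5-tetramethoxyphenol; 12 allyl bromide
Product: 13 1-(allyloxy)-2,3,4,5-tetramethoxybenzene
Conditions: K2CO3, acetone, reflux
Reagents that add atoms: none
Why: Williamson O-allylation of the phenoxide with a reactive primary allylic bromide.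

Step 7
Reactants: 13 1-(allyloxy)-2,3,4,5-tetramethoxybenzene
Product: 15 2-allyl-3,4,5,6-tetramethoxyphenol, via dienone 14 (not isolated)
Conditions: PhNEt2, 190 °C
Reagents that add atoms: none
Why: The aromatic Claisen rearrangement ([3,3]-sigmatropic shift) goes to the only unsubstituted ortho carbon and dienone 14 tautomerises, while migration toward the methoxylated ortho carbon is reversible and unproductive.

Step 8
Reactants: 15 2-allyl-3,4,5,6-tetramethoxyphenol
Product: 16 1-allyl-2-(benzyloxy)-3,4,5,6-tetramethoxybenzene
Conditions: BnBr, K2CO3, DMF, 60 °C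
Reagents that add atoms: benzyl bromide, BrCc1ccccc1
Why: Williamson benzylation gives an ether that keeps the ring B phenol from closing onto the later aldehyde and that is removable by hydrogenolysis.

Step 9
Reactants: 16 1-allyl-2-(benzyloxy)-3,4,5,6-tetramethoxybenzene
Product: 18 [2-(benzyloxy)-3,4,5,6-tetramethoxyphenyl]acetaldehyde, via ozonide 17 (not isolated)
Conditions: O3, CH2Cl2, −78 °C (Sudan Red 7B end point); PPh3, −78 °C to rt; used directly
Reagents that add atoms: ozone, [O-][O+]=O
Why: In this ozonolysis with reductive work-up the terminal alkene should react far faster than the fully substituted arene, and the dye end point avoids excess ozone.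

Step 10
Reactants: 7 2,3,4-trimethoxy-6-(tosylmethyl)phenol; 18 [2-(benzyloxy)-3,4,5,6-tetramethoxyphenyl]acetaldehyde
Product: 20 (3S)-3-[2-(benzyloxy)-3,4,5,6-tetramethoxyphenyl]-6,7,8-trimethoxychroman-2-ol (C2 anomers), via ortho-quinone methide 19 (not isolated)
Conditions: (S)-α,α-diphenylprolinol trimethylsilyl ether (20 mol %), Na2CO3, CH2Cl2, 0 °C to rt; 18 in excess
Reagents that add atoms: none
Why: Na2CO3 deprotonates the phenol of 7 and expels p-toluenesulfinate, releasing ortho-quinone methide 19 slowly, while the amine condenses with 18 to the E-enamine; the enamine β-carbon (future C3) adds to the exocyclic CH2 of 19 (future C4), which restores the aromaticity of ring A, the phenoxide then adds to the iminium carbon (future C2), and the water lost in enamine formation hydrolyses the N,O-aminal to lactol 20 and free catalyst. The closest known reaction type is the secondary-amine-catalysed formal (4+2) annulation (stepwise inverse-demand oxa-Diels–Alder) of in situ ortho-quinone methides from 2-(sulfonylmethyl)phenols with enolisable aldehydes, which gives 3-substituted chroman-2-ols. The pyran ring closes through O1–C2 by a 6-exo-trig attack of the phenoxide on the C=N+ bond, after the intermolecular C3–C4 bond formation. C3 is the only stereocentre that matters: the CPh2(OSiMe3) group blocks one face of the s-trans E-enamine, so the CH2 terminus enters from the open face and the (S)-catalyst should give (3S), whereas C2 is an anomeric centre that is erased in step 11. The step needs C-alkylation of the enamine to outrun oligomerisation of 19, N-alkylation of the catalyst and self-aldol reaction of 18; the three methoxy groups of ring A let 19 form under weak base and temper its electrophilicity, slow heterogeneous release keeps its concentration low, 18 is used in excess, the CH2 terminus removes any diastereoselectivity question at C4, and the benzyl ether keeps the ring B oxygen out of the reaction.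

Step 11
Reactants: 20 (3S)-3-[2-(benzyloxy)-3,4,5,6-tetramethoxyphenyl]-6,7,8-trimethoxychroman-2-ol
Product: 21 (3S)-3-[2-(benzyloxy)-3,4,5,6-tetramethoxyphenyl]-6,7,8-trimethoxychroman
Conditions: Et3SiH, BF3·OEt2, CH2Cl2, −78 to −30 °C, run directly after step 10
Reagents that add atoms: none
Why: In this ionic hydrogenation (reductive deoxygenation of a lactol) BF3 ionises the anomeric OH to the cyclic oxocarbenium ion, which Et3SiH should reduce at low temperature faster than H3 is lost, helped by the twisted, di-ortho-substituted ring B that offers little conjugation to an enol ether, so C3 stays (S).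

Step 12
Reactants: 21 (3S)-3-[2-(benzyloxy)-3,4,5,6-tetramethoxyphenyl]-6,7,8-trimethoxychroman
Product: 22 2,3,4,5-tetramethoxy-6-[(3S)-6,7,8-trimethoxychroman-3-yl]phenol
Conditions: H2 (1 atm), 10% Pd/C, EtOAc, rt
Reagents that add atoms: none
Why: Hydrogenolysis of the benzyl aryl ether should leave the methyl ethers, the chroman C–O bonds and C3 untouched.

Step 13
Reactants: 22 2,3,4,5-tetramethoxy-6-[(3S)-6,7,8-trimethoxychroman-3-yl]phenol
Product: 23 2,3,5-trimethoxy-6-[(3S)-6,7,8-trimethoxychroman-3-yl]cyclohexa-2,5-diene-1,4-dione (target)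
Conditions: PhI(OAc)2, MeCN/H2O, 0 °C
Reagents that add atoms: water, O
Why: In this hypervalent-iodine oxidation of a para-methoxyphenol to the para-quinone, the phenol is oxidised to the para-oxocarbenium ion, water adds at the methoxylated para carbon and methanol is lost, while ring A, which has no free phenol, and C3, under neutral conditions, should be unaffected.

**Compound list**

1 | 2,3,4-trimethoxybenzaldehyde | COc1ccc(C=O)c(OC)c1OC | starting material
2 | 2,3,4-trimethoxyphenyl formate | COc1ccc(OC=O)c(OC)c1OC | intermediate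
3 | 2,3,4-trimethoxyphenol | COc1ccc(O)c(OC)c1OC | intermediate
4 | 2-hydroxy-3,4,5-trimethoxybenzaldehyde | COc1cc(C=O)c(O)c(OC)c1OC | intermediate
5 | 6-(hydroxymethyl)-2,3,4-trimethoxyphenol | COc1cc(CO)c(O)c(OC)c1OC | intermediate
6 | sodium p-toluenesulfinate | Cc1ccc(cc1)S(=O)[O-].[Na+] | starting material
7 | 2,3,4-trimethoxy-6-(tosylmethyl)phenol | Cc1ccc(cc1)S(=O)(=O)Cc1cc(OC)c(OC)c(OC)c1O | intermediate
8 | 1,2,3,4-tetramethoxybenzene | COc1ccc(OC)c(OC)c1OC | starting material
9 | (2,3,4,5-tetramethoxyphenyl)lithium | [Li]c1cc(OC)c(OC)c(OC)c1OC | intermediate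
10 | dimethyl (2,3,4,5-tetramethoxyphenyl)boronate | COB(OC)c1cc(OC)c(OC)c(OC)c1OC | intermediate
11 | 2,3,4,5-tetramethoxyphenol | COc1cc(O)c(OC)c(OC)c1OC | intermediate
12 | allyl bromide | C=CCBr | starting material
13 | 1-(allyloxy)-2,3,4,5-tetramethoxybenzene | C=CCOc1cc(OC)c(OC)c(OC)c1OC | intermediate
14 | 6-allyl-2,3,4,5-tetramethoxycyclohexa-2,4-dien-1-one (racemic) | C=CCC1C(=O)C(OC)=C(OC)C(OC)=C1OC | intermediate
15 | 2-allyl-3,4,5,6-tetramethoxyphenol | C=CCc1c(O)c(OC)c(OC)c(OC)c1OC | intermediate
16 | 1-allyl-2-(benzyloxy)-3,4,5,6-tetramethoxybenzene | C=CCc1c(OCc2ccccc2)c(OC)c(OC)c(OC)c1OC | intermediate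
17 | 3-{[2-(benzyloxy)-3,4,5,6-tetramethoxyphenyl]methyl}-1,2,4-trioxolane (ozonide) | COc1c(OC)c(OC)c(OC)c(OCc2ccccc2)c1CC1OCOO1 | intermediate
18 | [2-(benzyloxy)-3,4,5,6-tetramethoxyphenyl]acetaldehyde | COc1c(OC)c(OC)c(OC)c(OCc2ccccc2)c1CC=O | intermediate
19 | 2,3,4-trimethoxy-6-methylidenecyclohexa-2,4-dien-1-one (ortho-quinone methide) | C=C1C=C(OC)C(OC)=C(OC)C1=O | intermediate
20 | (3S)-3-[2-(benzyloxy)-3,4,5,6-tetramethoxyphenyl]-6,7,8-trimethoxychroman-2-ol (C2 anomers) | COc1c(OC)c(OC)c(OC)c(OCc2ccccc2)c1[C@H]3C(O)Oc4c(cc(OC)c(OC)c4OC)C3 | intermediate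
21 | (3S)-3-[2-(benzyloxy)-3,4,5,6-tetramethoxyphenyl]-6,7,8-trimethoxychroman | COc1c(OC)c(OC)c(OC)c(OCc2ccccc2)c1[C@H]3COc4c(cc(OC)c(OC)c4OC)C3 | intermediate
22 | 2,3,4,5-tetramethoxy-6-[(3S)-6,7,8-trimethoxychroman-3-yl]phenol | COc1c(OC)c(OC)c(OC)c(O)c1[C@H]3COc4c(cc(OC)c(OC)c4OC)C3 | intermediate
23 | 2,3,5-trimethoxy-6-[(3S)-6,7,8-trimethoxychroman-3-yl]cyclohexa-2,5-diene-1,4-dione | COC1=C(OC)C(=O)C([C@H]2COc3c(cc(OC)c(OC)c3OC)C2)=C(OC)C1=O | target

**Count**

Total steps: 13. Longest linear sequence: 9 steps (steps 5–13, from 1,2,3,4-tetramethoxybenzene); the ring A branch (steps 1–4) joins at step 10.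

**Steps most likely to fail**

Step 10. The unsubstituted quinone methide may be consumed by oligomerisation or by N-alkylation of the amine catalyst before the hindered enamine captures it, and the α-aryl lactol may lose enantiopurity by enolisation of its open form. The fallback gives up the annulation and sets C3 by hydrogenation; it sets out from 18 and 4 and returns at 21. Pinnick oxidation of 18 (NaClO2, NaH2PO4, 2-methyl-2-butene, t-BuOH/H2O) should give [2-(benzyloxy)-3,4,5,6-tetramethoxyphenyl]acetic acid F1. Perkin condensation of F1 with salicylaldehyde 4 (Ac2O, Et3N, 120 °C) should give 3-[2-(benzyloxy)-3,4,5,6-tetramethoxyphenyl]-6,7,8-trimethoxy-2H-chromen-2-one F2. Reduction with i-Bu2AlH (CH2Cl2, −78 to 0 °C) should open the lactone to 6-[(1Z)-2-[2-(benzyloxy)-3,4,5,6-tetramethoxyphenyl]-3-hydroxyprop-1-en-1-yl]-2,3,4-trimethoxyphenol F3. Mitsunobu etherification (PPh3, DIAD, THF) should close it to 3-[2-(benzyloxy)-3,4,5,6-tetramethoxyphenyl]-6,7,8-trimethoxy-2H-chromene F4. Asymmetric hydrogenation of F4 (H2, [Ir(cod)(L)]B[3,5-(CF3)2C6H3]4 with L a chiral phosphine–oxazoline ligand of the enantiomer that delivers 3S, CH2Cl2) should then give 21 without touching the benzyl ether.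

Step 11. The oxocarbenium ion may lose H3 to a 4H-chromene faster than it takes up hydride, which would erode the configuration at C3 or stall the reduction. The fallback sets out from 20 and returns at 21. NaBH4 (MeOH, 0 °C) should reduce the open hydroxy-aldehyde form of the lactol to 6-[(2S)-2-[2-(benzyloxy)-3,4,5,6-tetramethoxyphenyl]-3-hydroxypropyl]-2,3,4-trimethoxyphenol F5, in which C3 is no longer α to a carbonyl. Mitsunobu etherification (PPh3, DIAD, THF, 0 °C) between the ring A phenol and the primary alcohol should then re-form O1–C2 and give 21 without passing through a cation.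

Step 9. Ozone may over-oxidise the electron-rich, penta-oxygenated ring or the benzylic ether CH2 before the alkene is fully consumed. The fallback sets out from 16 and returns at 18. Dihydroxylation (K2OsO4·2H2O cat., NMO, acetone/H2O) should give 3-[2-(benzyloxy)-3,4,5,6-tetramethoxyphenyl]propane-1,2-diol F6, and glycol cleavage with NaIO4 (THF/H2O, 0 °C) should then give 18 under conditions that do not attack the arene.

**Further compounds**

F1 | step 10 | [2-(benzyloxy)-3,4,5,6-tetramethoxyphenyl]acetic acid | COc1c(OC)c(OC)c(OC)c(OCc2ccccc2)c1CC(=O)O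
F2 | step 10 | 3-[2-(benzyloxy)-3,4,5,6-tetramethoxyphenyl]-6,7,8-trimethoxy-2H-chromen-2-one | COc1c(OC)c(OC)c(OC)c(OCc2ccccc2)c1C3=Cc4cc(OC)c(OC)c(OC)c4OC3=O
F3 | step 10 | 6-[(1Z)-2-[2-(benzyloxy)-3,4,5,6-tetramethoxyphenyl]-3-hydroxyprop-1-en-1-yl]-2,3,4-trimethoxyphenol | OC/C(c1c(OC)c(OC)c(OC)c(OC)c1OCc1ccccc1)=C\c1cc(OC)c(OC)c(OC)c1O
F4 | step 10 | 3-[2-(benzyloxy)-3,4,5,6-tetramethoxyphenyl]-6,7,8-trimethoxy-2H-chromene | COc1c(OC)c(OC)c(OC)c(OCc2ccccc2)c1C3=Cc4cc(OC)c(OC)c(OC)c4OC3
F5 | step 11 | 6-[(2S)-2-[2-(benzyloxy)-3,4,5,6-tetramethoxyphenyl]-3-hydroxypropyl]-2,3,4-trimethoxyphenol | COc1c(OC)c(OC)c(OC)c(OCc2ccccc2)c1[C@@H](CO)Cc3cc(OC)c(OC)c(OC)c3O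
F6 | step 9 | 3-[2-(benzyloxy)-3,4,5,6-tetramethoxyphenyl]propane-1,2-diol | COc1c(OC)c(OC)c(OC)c(OCc2ccccc2)c1CC(O)CO
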